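**Plan**

1. Retrosynthesis: the C–Cl bond at the CHCl carbon next to the ring CH2 is cut first (SN2 inversion of an equatorial carbinol). Then, in one event, the ring bond between the C(CH3)2 carbon and its CHCl neighbour is cut together with both C–Br bonds (bromonium-induced, diene-terminated cyclization with bromide capture). The acyclic (Z)-chlorodienol is cut at its vinyl–C and C–Cl bonds (anti-carbomagnesiation/chlorination of an alkynol), and the alkynol at its carbinol–allyl bond.
2. Forward: a three-carbon ynal, an allyl group, the C(CH3)2 cap (cross-metathesis) and a vinyl group are joined into the ten-carbon chain (steps 1–5). The single ring, the cyclohexane, closes in step 6. Steps 7–8 turn the carbinol into the chloride.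
3. Enabling feature: in the ring the C(CH3)2 carbon lies between CHBr and CHCl, the pattern left when a bromonium ion on a prenyl terminus is opened at its tertiary carbon by a chlorovinyl carbon. The unit CHCl–C(=CH–CH2Br) is a 1-chloro-1,3-diene that has taken the cation at one end and bromide at the other.
4. Stereochemistry: one carbinol centre is set by catalytic asymmetric allylation. Equatorial in the chair of step 6, it relays to the CHBr centre (anti bromonium opening), to the neighbouring CHCl centre (Z-chloroalkene geometry) and, through A(1,3) strain, to the alkene geometry. Its own inversion in step 8 gives the last CHCl centre.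

Key step: step 6

Remark: (R)-BINOL is taken to give the 3R carbinol from the ynal, as it does for aldehydes whose substituent outranks allyl; the mirror-image ligand would be used if the sense were opposite.

Step 1
Reactants: 1 3-(trimethylsilyl)prop-2-ynal; 2 allyltributylstannane
Product: 3 (3R)-1-(trimethylsilyl)hex-5-en-1-yn-3-ol
Conditions: 2 (1.2 equiv), (R)-BINOL (10 mol%), Ti(OiPr)4 (10 mol%), 4 Å molecular sieves, CH2Cl2, −20 °C; aq NaHCO3
Reagents that add atoms: none
Why: Keck-type catalytic asymmetric allylation, in which the BINOL–titanium Lewis acid shields one face of the aldehyde; this sets the only stereocentre that is not made by relay.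

Step 2
Reactants: 3 (3R)-1-(trimethylsilyl)hex-5-en-1-yn-3-ol; 4 2-methylbut-2-ene
Product: 5 (3R)-6-methyl-1-(trimethylsilyl)hept-5-en-1-yn-3-ol
Conditions: 4 (excess, co-solvent), second-generation Grubbs catalyst (3 mol%), CH2Cl2, 40 °C
Reagents that add atoms: none
Why: Olefin cross-metathesis of the terminal alkene with 2-methylbut-2-ene should give the trisubstituted prenyl-type alkene; the silylated alkyne and the free alcohol are tolerated and no stereocentre is touched.

Step 3
Reactants: 5 (3R)-6-methyl-1-(trimethylsilyl)hept-5-en-1-yn-3-ol
Product: 6 (3R)-6-methylhept-5-en-1-yn-3-ol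
Conditions: K2CO3, MeOH, 23 °C
Reagents that add atoms: none
Why: Base-catalysed methanolysis of the alkynyl C–Si bond frees the terminal alkyne needed in step 4 and leaves the carbinol centre untouched.

Step 4
Reactants: 6 (3R)-6-methylhept-5-en-1-yn-3-ol; 7 vinylmagnesium chloride
Product: 9 (4R)-3-[(Z)-chloromethylidene]-7-methylocta-1,6-dien-4-ol, via dimagnesium chelate 8 (not isolated)
Conditions: 7 (4 equiv), CuI (10 mol%), THF, −20 to 23 °C; then NCS (5 equiv), −40 to 0 °C; aq NH4Cl
Reagents that add atoms: N-chlorosuccinimide, O=C1CCC(=O)N1Cl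
Why: Alkoxide-directed, copper-catalysed anti-carbomagnesiation of a propargylic alcohol puts vinyl on the internal alkyne carbon and magnesium on the terminal carbon inside a five-membered chelate; electrophilic chlorination with retention then places chlorine cis to the carbinol carbon (Z alkene).

Step 5
Reactants: 9 (4R)-3-[(Z)-chloromethylidene]-7-methylocta-1,6-dien-4-ol
Product: 10 (4R)-3-[(Z)-chloromethylidene]-7-methylocta-1,6-dien-4-yl 2,2-dimethylpropanoate
Conditions: PivCl, pyridine, DMAP (cat.), CH2Cl2, 0 to 23 °C
Reagents that add atoms: pivaloyl chloride, CC(C)(C)C(Cl)=O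
Why: DMAP-catalysed acylation; the bulky, weakly nucleophilic pivalate keeps the oxygen from capturing the bromonium ion in step 6, serves there as the equatorial anchor, and is removed in step 7.

Step 6
Reactants: 10 (4R)-3-[(Z)-chloromethylidene]-7-methylocta-1,6-dien-4-yl 2,2-dimethylpropanoate
Product: 11 (1R,3S,5S)-5-bromo-2-[(Z)-2-bromoethylidene]-3-chloro-4,4-dimethylcyclohexyl 2,2-dimethylpropanoate
Conditions: Et2SBr·SbCl5Br (1.1 equiv), MeNO2, −25 °C, 10 min; aq Na2SO3/NaHCO3; then LiBr (5 equiv), acetone, 23 °C
Reagents that add atoms: bromodiethylsulfonium bromopentachloroantimonate, CC[S+](Br)CC.Br[Sb-](Cl)(Cl)(Cl)(Cl)Cl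
Why: Proposed new method: Br+ is passed reversibly from the sulfonium reagent to the electron-rich trisubstituted alkene, the bromonium ion is opened anti at its tertiary carbon by the chlorine-bearing terminus of the 1-chloro-1,3-diene (6-endo-trig closure through a chair), and the allyl cation so formed takes bromide from the antimonate at its primary end, a net 1,4-addition across the diene; the closest known reaction types are the bromonium-induced cyclization of myrcene-type 1,5-dienes and halonium polyene cyclizations with this reagent, neither of which has been shown with a chlorovinyl carbon as the nucleophile. The CHBr centre follows from anti opening in the chair that holds the pivalate of the existing carbinol centre equatorial, because the other chair would place the pivalate syn-diaxial to the incoming chlorine, and the two bromonium diastereomers can interconvert by Br+ transfer so that the matched one is drained. The CHCl centre is fixed by the Z geometry of the chloroalkene: the chlorine cis to the carbinol carbon becomes axial, trans to both bromine and pivalate. The exocyclic alkene geometry is governed by A(1,3) strain, since with the pivalate equatorial only the isomer with CH2Br on the CHCl side is unstrained, and the LiBr stage lets the allylic bromide equilibrate to it and would turn any allylic chloride into the bromide. The step needs six- over seven-membered closure and C- over O-capture of the bromonium ion; the chair six-ring path at the tertiary carbon and the hindered, weakly nucleophilic ester oxygen should secure both.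

Step 7
Reactants: 11 (1R,3S,5S)-5-bromo-2-[(Z)-2-bromoethylidene]-3-chloro-4,4-dimethylcyclohexyl 2,2-dimethylpropanoate
Product: 12 (1R,3S,5S)-5-bromo-2-[(Z)-2-bromoethylidene]-3-chloro-4,4-dimethylcyclohexan-1-ol
Conditions: i-Bu2AlH (2.5 equiv), CH2Cl2, −78 °C; aq potassium sodium tartrate
Reagents that add atoms: none
Why: Reductive ester cleavage at low temperature should spare the alkyl and allylic halides and avoids the basic or nucleophilic media that would displace the primary allylic bromide.

Step 8
Reactants: 12 (1R,3S,5S)-5-bromo-2-[(Z)-2-bromoethylidene]-3-chloro-4,4-dimethylcyclohexan-1-ol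
Product: 13 (2S,4S,6S)-6-bromo-3-[(Z)-2-bromoethylidene]-2,4-dichloro-1,1-dimethylcyclohexane
Conditions: PPh3 (1.3 equiv), hexachloroacetone (3 equiv), CH2Cl2, −20 to 0 °C
Reagents that add atoms: hexachloroacetone, ClC(Cl)(Cl)C(=O)C(Cl)(Cl)Cl
Why: Appel-type chlorination of an allylic alcohol: chloride displaces the alkoxyphosphonium group by SN2 with inversion and little allylic transposition, turning the equatorial carbinol into the axial chloride cis to the other chlorine.

**Compound list**

1 | 3-(trimethylsilyl)prop-2-ynal | C[Si](C)(C)C#CC=O | starting material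
2 | allyltributylstannane | C=CC[Sn](CCCC)(CCCC)CCCC | starting material
3 | (3R)-1-(trimethylsilyl)hex-5-en-1-yn-3-ol | C[Si](C)(C)C#C[C@H](O)CC=C | intermediate
4 | 2-methylbut-2-ene | CC=C(C)C | starting material
5 | (3R)-6-methyl-1-(trimethylsilyl)hept-5-en-1-yn-3-ol | C[Si](C)(C)C#C[C@H](O)CC=C(C)C | intermediate
6 | (3R)-6-methylhept-5-en-1-yn-3-ol | C#C[C@H](O)CC=C(C)C | intermediate
7 | vinylmagnesium chloride | C=C[Mg]Cl | starting material
8 | dimagnesium chelate: chloromagnesium alkoxide of 9 carrying ClMg in place of Cl on the terminal alkene carbon, cis to the carbinol carbon | Cl[Mg]/C=C(/C=C)[C@H](O[Mg]Cl)CC=C(C)C | intermediate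
9 | (4R)-3-[(Z)-chloromethylidene]-7-methylocta-1,6-dien-4-ol | Cl/C=C(/C=C)[C@H](O)CC=C(C)C | intermediate
10 | (4R)-3-[(Z)-chloromethylidene]-7-methylocta-1,6-dien-4-yl 2,2-dimethylpropanoate | Cl/C=C(/C=C)[C@H](OC(=O)C(C)(C)C)CC=C(C)C | intermediate
11 | (1R,3S,5S)-5-bromo-2-[(Z)-2-bromoethylidene]-3-chloro-4,4-dimethylcyclohexyl 2,2-dimethylpropanoate | CC1(C)[C@@H](Br)C[C@@H](OC(=O)C(C)(C)C)/C(=C/CBr)[C@@H]1Cl | intermediate
12 | (1R,3S,5S)-5-bromo-2-[(Z)-2-bromoethylidene]-3-chloro-4,4-dimethylcyclohexan-1-ol | CC1(C)[C@@H](Br)C[C@@H](O)/C(=C/CBr)[C@@H]1Cl | intermediate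
13 | (2S,4S,6S)-6-bromo-3-[(Z)-2-bromoethylidene]-2,4-dichloro-1,1-dimethylcyclohexane | CC1(C)[C@@H](Br)C[C@H](Cl)/C(=C/CBr)[C@@H]1Cl | target

Total step count: 8. Longest linear sequence: 8 steps (from 1).

**Steps most likely to fail**

First, step 6, which bears the label. The bromonium ion may be captured by halide before the weakly nucleophilic chlorodiene closes the ring. Closure may also run through the unsubstituted diene terminus to a seven-membered ring, the allyl cation may lose a proton, or the mismatched bromonium face may react. The fallback uses known reaction types only, sets out from 6 and returns at 11. Copper-catalysed anti-carbomagnesiation of 6 with Me3SiCH2MgCl and chlorination with NCS should give the allylsilane (1E,3R)-1-chloro-6-methyl-2-[(trimethylsilyl)methyl]hepta-1,5-dien-3-ol F1. Pivaloylation gives (1E,3R)-1-chloro-6-methyl-2-[(trimethylsilyl)methyl]hepta-1,5-dien-3-yl 2,2-dimethylpropanoate F2. An allylsilane-terminated bromonium cyclization (Et2SBr·SbCl5Br, MeNO2, −25 °C), in which the beta-silyl cation makes the chlorovinyl carbon a competent nucleophile and closes the seven-ring path, should give (1R,3S,5S)-5-bromo-3-chloro-4,4-dimethyl-2-methylidenecyclohexyl 2,2-dimethylpropanoate F3 by the same chair. Ozonolysis (O3, then Me2S) gives the ketone (1R,3R,5S)-5-bromo-3-chloro-4,4-dimethyl-2-oxocyclohexyl 2,2-dimethylpropanoate F4. Addition of CH2=CHMgBr/CeCl3 at −78 °C gives the tertiary allylic alcohol (1R,3R,5S)-5-bromo-3-chloro-2-ethenyl-2-hydroxy-4,4-dimethylcyclohexyl 2,2-dimethylpropanoate F5 (either carbinol epimer serves). PBr3 with allylic transposition, followed by LiBr equilibration under the same A(1,3) control, returns 11.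

Second, step 8. Chloride may attack with allylic transposition instead of directly, axial attack beside the axial chlorine may be slow, and bromide–chloride exchange may occur at the primary allylic carbon. The fallback sets out from 12 and returns at 13. Mesylation (MsCl, Et3N, CH2Cl2, −20 °C) gives (1R,3S,5S)-5-bromo-2-[(Z)-2-bromoethylidene]-3-chloro-4,4-dimethylcyclohexyl methanesulfonate F6. Excess LiCl in DMF displaces the mesylate with inversion and is allowed to exchange the primary allylic bromide completely, giving (2S,4S,6S)-6-bromo-2,4-dichloro-3-[(Z)-2-chloroethylidene]-1,1-dimethylcyclohexane F7. A Finkelstein reaction (excess LiBr, acetone), selective for the primary allylic chloride, then gives 13.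

Third, step 4. Chlorination of the chelated alkenylmagnesium may be inefficient, with protonation or homocoupling taking its place. The fallback sets out from 6 (with 7) and returns at 9. Quenching the same chelate with I2, the halogenation best precedented for such chelates, should give (4R)-3-[(Z)-iodomethylidene]-7-methylocta-1,6-dien-4-ol F8. Copper-mediated iodine-for-chlorine exchange (CuCl, NMP, 110 °C), which keeps the alkene geometry, then gives 9.

Further compounds
F1 | step 6 | (1E,3R)-1-chloro-6-methyl-2-[(trimethylsilyl)methyl]hepta-1,5-dien-3-ol | Cl/C=C(/C[Si](C)(C)C)[C@H](O)CC=C(C)C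
F2 | step 6 | (1E,3R)-1-chloro-6-methyl-2-[(trimethylsilyl)methyl]hepta-1,5-dien-3-yl 2,2-dimethylpropanoate | Cl/C=C(/C[Si](C)(C)C)[C@H](OC(=O)C(C)(C)C)CC=C(C)C
F3 | step 6 | (1R,3S,5S)-5-bromo-3-chloro-4,4-dimethyl-2-methylidenecyclohexyl 2,2-dimethylpropanoate | CC1(C)[C@@H](Br)C[C@@H](OC(=O)C(C)(C)C)C(=C)[C@@H]1Cl
F4 | step 6 | (1R,3R,5S)-5-bromo-3-chloro-4,4-dimethyl-2-oxocyclohexyl 2,2-dimethylpropanoate | CC1(C)[C@@H](Br)C[C@@H](OC(=O)C(C)(C)C)C(=O)[C@@H]1Cl
F5 | step 6 | (1R,3R,5S)-5-bromo-3-chloro-2-ethenyl-2-hydroxy-4,4-dimethylcyclohexyl 2,2-dimethylpropanoate (either epimer at the new carbinol carbon) | CC1(C)[C@@H](Br)C[C@@H](OC(=O)C(C)(C)C)C(O)(C=C)[C@@H]1Cl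
F6 | step 8 | (1R,3S,5S)-5-bromo-2-[(Z)-2-bromoethylidene]-3-chloro-4,4-dimethylcyclohexyl methanesulfonate | CC1(C)[C@@H](Br)C[C@@H](OS(C)(=O)=O)/C(=C/CBr)[C@@H]1Cl
F7 | step 8 | (2S,4S,6S)-6-bromo-2,4-dichloro-3-[(Z)-2-chloroethylidene]-1,1-dimethylcyclohexane | CC1(C)[C@@H](Br)C[C@H](Cl)/C(=C/CCl)[C@@H]1Cl
F8 | step 4 | (4R)-3-[(Z)-iodomethylidene]-7-methylocta-1,6-dien-4-ol | I/C=C(/C=C)[C@H](O)CC=C(C)C
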